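## Retrosynthetic overview

1. Target 17 ← O‑demethylation and hydrodebromination of macrocycle 15. The 19‑membered macrocycle is the only ring formed, and it is closed last.
2. 15 ← oxidative phenol C–O coupling (ring B phenol oxygen onto the ortho carbon of the oxidised ring A phenol) of the open‑chain tribromo bisphenol 13, the laboratory counterpart of the phenol coupling of hydroxybibenzyls in liverworts.
3. 13 ← ortho‑bromination of bisphenol 12 ← hydrogenation/debenzylation of bis‑stilbene 11.
4. 11 ← Ullmann diaryl ether (C–O–D) from bromostilbene 5 and hydroxystilbene 10.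
5. 5 and 10 ← one‑pot Wittig reactions of cheap benzaldehydes and benzyl building blocks.

Assumption: the target SMILES has no stereocentre or stereogenic axis, so the compound is achiral and no stereocontrol is needed; stilbenes 5, 10 and 11 are E/Z mixtures (drawn without geometry) that converge on hydrogenation.

Ring labels: A and C are the 3,4‑dihydroxy‑5‑aryloxyphenyl rings, B is the 1,4‑phenylene and D the 1,3‑phenylene. Ethers are A–O–B and C–O–D; bridges are B–CH2CH2–C and D–CH2CH2–A.

## Route

Step 1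
Reactants: 1 3‑bromo‑4,5‑dimethoxybenzaldehyde; 2 4‑(benzyloxy)benzyl chloride; 3 triphenylphosphine
Product: 5 5‑{2‑[4‑(benzyloxy)phenyl]ethenyl}‑1‑bromo‑2,3‑dimethoxybenzene (E/Z mixture), via phosphonium chloride 4 (not isolated)
Conditions: 2 + PPh3, toluene, 110 °C, 12 h; then KOt‑Bu (1.1 equiv), THF, 0 °C; then 1, 0 °C → rt
Reagents that add atoms: none
Why: One‑pot quaternisation/Wittig olefination of a semistabilised benzylic ylide with an aromatic aldehyde; the aryl bromide is inert and the E/Z ratio is irrelevant because the alkene is hydrogenated in step 4.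

Step 2
Reactants: 6 3‑hydroxybenzyl alcohol; 7 triphenylphosphine hydrobromide; 8 4‑(benzyloxy)‑3‑methoxybenzaldehyde
Product: 10 3‑{2‑[4‑(benzyloxy)‑3‑methoxyphenyl]ethenyl}phenol (E/Z mixture), via phosphonium bromide 9 (not isolated)
Conditions: 6 + PPh3·HBr, MeCN, reflux, 3 h; evaporate; then KOt‑Bu (2.2 equiv), THF, 0 °C; then 8, rt; aq NH4Cl
Reagents that add atoms: none
Why: PPh3·HBr converts the benzylic alcohol directly into the phosphonium salt, and the second equivalent of base holds the phenol as phenoxide so the ylide survives for the Wittig olefination with 8.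

Step 3
Reactants: 5 bromostilbene; 10 hydroxystilbene
Product: 11 1‑{2‑[4‑(benzyloxy)phenyl]ethenyl}‑3‑(3‑{2‑[4‑(benzyloxy)‑3‑methoxyphenyl]ethenyl}phenoxy)‑4,5‑dimethoxybenzene (bis‑stilbene with the C–O–D ether)
Conditions: CuI (10 mol %), picolinic acid (20 mol %), K3PO4 (2 equiv), DMSO, 90 °C, 24 h
Reagents that add atoms: none
Why: Ligand‑accelerated Ullmann diaryl ether synthesis; 10 carries the only free phenol and 5 the only aryl halide, and picolinic acid/Cu tolerates the ortho‑methoxy, electron‑rich bromide.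

Step 4
Reactants: 11 bis‑stilbene diaryl ether
Product: 12 4‑[2‑(3‑{5‑[2‑(4‑hydroxyphenyl)ethyl]‑2,3‑dimethoxyphenoxy}phenyl)ethyl]‑2‑methoxyphenol (open‑chain bisphenol)
Conditions: H2 (1 atm), 10 % Pd/C, THF/MeOH, rt
Reagents that add atoms: none
Why: Catalytic hydrogenation saturates both stilbene double bonds and hydrogenolyses both benzyl ethers in one operation, freeing exactly the ring A and ring B phenols while the methyl and diaryl ethers stay.

Step 5
Reactants: 12 open‑chain bisphenol
Product: 13 2,6‑dibromo‑4‑{2‑[3‑(3‑{2‑(3‑bromo‑4‑hydroxy‑5‑methoxyphenyl)ethyl}phenoxy)‑4,5‑dimethoxyphenyl]ethyl}phenol (tribromide)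
Conditions: NBS (3.05 equiv), i‑Pr2NH (10 mol %), CH2Cl2, 0 °C
Reagents that add atoms: N‑bromosuccinimide, O=C1CCC(=O)N1Br
Why: Amine‑catalysed ortho‑selective electrophilic bromination of phenols; it fills the three positions ortho to the two free OH groups (para positions are blocked by the alkyl chains) and leaves the non‑phenolic rings C and D alone.

Step 6
Reactants: 13 tribromide
Product: 15 macrocyclic dibromo trimethyl ether (ring A: 3‑aryloxy‑4‑hydroxy‑5‑methoxy; ring B: 3,5‑dibromo‑1,4‑phenylene; ring C: 3,4‑dimethoxy‑5‑aryloxy), via quinol methyl ether 14 (not isolated)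
Conditions: Tl(NO3)3·3H2O (2 equiv), pyridine (6 equiv), THF/MeOH 5:1, 1 mM, −20 → 0 °C; then Zn dust, AcOH, rt
Reagents that add atoms: methanol, CO (its methoxy group is held only in 14 and is given back in the zinc reduction)
Why: Proposed new method: Tl(III) oxidises the more electron‑rich bromoguaiacol ring A to a phenoxonium ion, the less oxidisable 2,6‑dibromophenol oxygen of ring B attacks its bromine‑bearing ortho carbon intramolecularly with irreversible loss of bromide (attack at the methoxy‑bearing carbon should give only a mixed ketal that reverts under the pyridine buffer), methanol traps the resulting cation as quinol ether 14 and Zn/AcOH rearomatises it to 15 without creating a stereocentre; the closest known reaction is the thallium(III) nitrate oxidative phenol coupling of o,o′‑dihalophenols to isodityrosine‑type macrocyclic diaryl ethers followed by reductive rearomatisation, extended here to a 2‑bromo‑6‑methoxyphenol acceptor and a 19‑membered bis(bibenzyl) ring.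

Step 7
Reactants: 15 macrocyclic dibromo trimethyl ether
Product: 16 macrocyclic trimethyl ether (15 without the two bromines)
Conditions: H2 (1 atm), 10 % Pd/C, Et3N (3 equiv), EtOAc/MeOH, rt
Reagents that add atoms: none
Why: Pd‑catalysed hydrodehalogenation removes both aryl bromides under conditions that leave diaryl ethers, methyl ethers and the free phenol untouched.

Step 8
Reactants: 16 macrocyclic trimethyl ether
Product: 17 target CNP0511668.0
Conditions: BBr3 (10 equiv), CH2Cl2, −78 °C → rt; then MeOH/H2O, 0 °C (degassed work‑up)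
Reagents that add atoms: none
Why: BBr3 Lewis‑acid ether cleavage removes the three aryl methyl ethers and does not cleave diaryl ethers, giving the two catechols of the achiral target.

## Compound list

1 | 3‑bromo‑4,5‑dimethoxybenzaldehyde | COc1cc(C=O)cc(Br)c1OC | starting material
2 | 4‑(benzyloxy)benzyl chloride | ClCc1ccc(OCc2ccccc2)cc1 | starting material
3 | triphenylphosphine | c1ccc(cc1)P(c1ccccc1)c1ccccc1 | starting material
4 | [4‑(benzyloxy)benzyl]triphenylphosphonium chloride | [Cl-].c1ccc(cc1)[P+](Cc1ccc(OCc2ccccc2)cc1)(c1ccccc1)c1ccccc1 | intermediate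
5 | 5‑{2‑[4‑(benzyloxy)phenyl]ethenyl}‑1‑bromo‑2,3‑dimethoxybenzene (E/Z mixture) | COc1cc(C=Cc2ccc(OCc3ccccc3)cc2)cc(Br)c1OC | intermediate
6 | 3‑hydroxybenzyl alcohol | OCc1cccc(O)c1 | starting material
7 | triphenylphosphine hydrobromide | [Br-].c1ccc(cc1)[PH+](c1ccccc1)c1ccccc1 | starting material
8 | 4‑(benzyloxy)‑3‑methoxybenzaldehyde (O‑benzylvanillin) | COc1cc(C=O)ccc1OCc1ccccc1 | starting material
9 | (3‑hydroxybenzyl)triphenylphosphonium bromide | [Br-].Oc1cccc(C[P+](c2ccccc2)(c2ccccc2)c2ccccc2)c1 | intermediate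
10 | 3‑{2‑[4‑(benzyloxy)‑3‑methoxyphenyl]ethenyl}phenol (E/Z mixture) | COc1cc(C=Cc2cccc(O)c2)ccc1OCc1ccccc1 | intermediate
11 | bis‑stilbene diaryl ether (C–O–D ether; rings A and B O‑benzylated) | COc1cc(C=Cc2ccc(OCc3ccccc3)cc2)cc(Oc2cccc(C=Cc3ccc(OCc4ccccc4)c(OC)c3)c2)c1OC | intermediate
12 | 4‑[2‑(3‑{5‑[2‑(4‑hydroxyphenyl)ethyl]‑2,3‑dimethoxyphenoxy}phenyl)ethyl]‑2‑methoxyphenol | COc1cc(CCc2ccc(O)cc2)cc(Oc2cccc(CCc3ccc(O)c(OC)c3)c2)c1OC | intermediate
13 | tribromide (ring A 3‑bromo‑4‑hydroxy‑5‑methoxyphenyl; ring B 3,5‑dibromo‑4‑hydroxyphenyl) | COc1cc(CCc2cc(Br)c(O)c(Br)c2)cc(Oc2cccc(CCc3cc(Br)c(O)c(OC)c3)c2)c1OC | intermediate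
14 | macrocyclic para‑quinol methyl ether (ring A as 2‑aryloxy‑4,6‑dimethoxy‑4‑alkylcyclohexa‑2,5‑dienone; racemic at the quinol carbon) | COC1=CC2(OC)C=C(C1=O)Oc1c(Br)cc(cc1Br)CCc1cc(OC)c(OC)c(c1)Oc1cccc(c1)CC2 | intermediate
15 | macrocyclic dibromo trimethyl ether | COc1cc2cc(c1O)Oc1c(Br)cc(cc1Br)CCc1cc(OC)c(OC)c(c1)Oc1cccc(c1)CC2 | intermediate
16 | macrocyclic trimethyl ether | COc1cc2cc(c1O)Oc1ccc(cc1)CCc1cc(OC)c(OC)c(c1)Oc1cccc(c1)CC2 | intermediate
17 | CNP0511668.0 (achiral) | Oc1cc2cc(c1O)Oc1ccc(cc1)CCc1cc(O)c(O)c(c1)Oc1cccc(c1)CC2 | target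

## Step count and risks

Total steps: 8. Longest linear sequence: 7 (step 1 or step 2, then steps 3–8).

Steps most likely to fail:

Step 6 (oxidative macrocyclisation). The acceptor is a bromoguaiacol, not the usual dihalophenol, so the ring B oxygen may attack the methoxy‑bearing carbon and oligomers may form. The fallback sets out from 12 and comes back at 17. It replaces oxidative coupling by a copper‑mediated ring closure. Silylate the unhindered ring B phenol selectively (TIPSCl, imidazole, DMF, 0 °C) to the mono‑TIPS ether F1. Brominate the guaiacol ring ortho to its OH (NBS 1 equiv, cat. i‑Pr2NH) to the bromophenol F2. Methylate it (MeI, K2CO3, acetone) to the methyl ether F3. Remove the silyl group (TBAF, THF) to the phenol F4. Close the A–O–B ether by intramolecular Ullmann coupling at high dilution (CuI, N,N‑dimethylglycine, Cs2CO3, dioxane, 100 °C) to the macrocyclic tetramethyl ether F5. Demethylate with BBr3 as in step 8 to reach 17.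

Step 3 (Ullmann ether with an ortho‑methoxy, electron‑rich bromide). The fallback sets out from 5 and comes back at 11. It reverses the polarity of the aryl partner. Miyaura borylation (B2pin2, Pd(dppf)Cl2, KOAc, dioxane, 90 °C) gives the pinacol boronate F6. Chan–Lam–Evans coupling of F6 with phenol 10 (Cu(OAc)2, pyridine, B(OH)3, 4 Å sieves, air, MeCN, 60 °C) then gives 11.

Step 5 (threefold bromination; risk of attack para to OMe on ring A or on rings C/D). The fallback sets out from 12 and comes back at 16. It switches to phenolate‑specific iodination (I2, KI, aq NaHCO3/MeOH, rt), which halogenates only ortho to an ionised phenol and gives the triiodide F7. The step 6 conditions convert F7 through the diiodo quinol methyl ether F8 (not isolated; iodide is the leaving group on ring A) into the macrocyclic diiodide F9. The step 7 hydrogenolysis of F9 gives 16.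

## Further compounds

F1 | step 6 | mono‑TIPS ether of 12 (ring B O‑silylated) | COc1cc(CCc2ccc(O[Si](C(C)C)(C(C)C)C(C)C)cc2)cc(Oc2cccc(CCc3ccc(O)c(OC)c3)c2)c1OC
F2 | step 6 | ring A bromophenol of F1 | COc1cc(CCc2ccc(O[Si](C(C)C)(C(C)C)C(C)C)cc2)cc(Oc2cccc(CCc3cc(Br)c(O)c(OC)c3)c2)c1OC
F3 | step 6 | ring A methyl ether of F2 | COc1cc(CCc2ccc(O[Si](C(C)C)(C(C)C)C(C)C)cc2)cc(Oc2cccc(CCc3cc(Br)c(OC)c(OC)c3)c2)c1OC
F4 | step 6 | desilylated bromo phenol | COc1cc(CCc2ccc(O)cc2)cc(Oc2cccc(CCc3cc(Br)c(OC)c(OC)c3)c2)c1OC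
F5 | step 6 | macrocyclic tetramethyl ether | COc1cc2cc(c1OC)Oc1ccc(cc1)CCc1cc(OC)c(OC)c(c1)Oc1cccc(c1)CC2
F6 | step 3 | pinacol boronate of 5 | COc1cc(C=Cc2ccc(OCc3ccccc3)cc2)cc(B2OC(C)(C)C(C)(C)O2)c1OC
F7 | step 5 | triiodide analogue of 13 | COc1cc(CCc2cc(I)c(O)c(I)c2)cc(Oc2cccc(CCc3cc(I)c(O)c(OC)c3)c2)c1OC
F8 | step 5 | diiodo quinol methyl ether (not isolated) | COC1=CC2(OC)C=C(C1=O)Oc1c(I)cc(cc1I)CCc1cc(OC)c(OC)c(c1)Oc1cccc(c1)CC2
F9 | step 5 | macrocyclic diiodide | COc1cc2cc(c1O)Oc1c(I)cc(cc1I)CCc1cc(OC)c(OC)c(c1)Oc1cccc(c1)CC2
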